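Remark on the chemistry: cyclobutene (16) is not assumed to be purchasable and is made in step 9; lactol 8 is drawn in its closed form, which equilibrates with the open hydroxy aldehyde. Atom numbers are those of the target: ring A C1–C6, ring B C4/C5/C7/C12, ring C C7/C8/C11/C12, ring D C8–C11, chain C1′–C8′ (C8′ on oxygen).

## Analysis of the target

CNP0193334.1 (27) is a 2-O-alkylglycerol: the secondary oxygen of propane-1,3-diol carries an unbranched C8 chain that ends at C1 of a cyclohexane (ring A), and ring A is fused through C4–C5 to a linear ladder of three cyclobutanes, rings B, C and D. There are seven stereocentres, C1 and the six contiguous ladder carbons C4, C5, C7, C12, C8 and C11. Every ring fusion is cis, neighbouring rings lie anti across rings B and C, and the hydrogens on C1, C4 and C5 share one face of ring A, so the chain is cis to ring B. C1 is (S) and is separated from the nearest ladder centre by a methylene group, so its relation to the ladder cannot be set by simple proximity. The hydrocarbon core has no functional group. Its strained fused cyclobutanes are best kept away from hydrogenolysis catalysts, from long-lived radicals or cations on ring carbons and from strong heating while unsaturated; the other sensitive points are the 1,3-diol and, once C1′ is a carbonyl group, the epimerisable C1. The difficulty is to build six contiguous cyclobutane stereocentres in the anti-ladder arrangement with nothing to direct the reagents, and to tie the absolute configuration and the remote C1 centre to that ladder. The plan rests on one feature: ring A with C1, C1′ and the C4–C5 bond is (S)-cyclohex-3-ene-1-carboxylic acid 1 (carboxyl carbon = C1′, alkene = C4=C5), and ring B is this alkene plus C7 and C12, which can be brought in as a cyclopropane carbon and the carbene carbon attached to it, from the face of ring A that C1′ marks.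

## Retrosynthetic reasoning

The last operation only releases the diol: 27 is traced back to the cyclic acetal 26, in which one acid-labile group masks both primary hydroxyl groups. This mask is preferred to ethers that need hydrogenolysis, because the final deprotection then needs nothing harsher than dilute aqueous acid, which the cyclobutanes and the dialkyl ether tolerate.

The chain is cut at C1′–C2′. Saturated 26 comes from alkene 25, and 25 from aldehyde 19 and ylide 24. C1′ is the carboxyl carbon of 1 and is therefore in the core from the first step, while the other seven chain carbons and the glycerol unit form a separate, robust piece: 24 from phosphonium salt 23, 23 from bromide 22, and 22 from alcohol 20 and dibromide 21. A cut at C1–C1′ would force C1 to be made as a new stereocentre. The forward steps must join the pieces without epimerising C1 of 19 and must saturate the alkene without a metal surface.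

Aldehyde 19 is the oxidation product of alcohol 18, which is released from silyl ether 17. The silyl group is carried from the stage of the key step, so the core needs no further protecting-group change.

Rings C and D are removed together. Cutting C7–C8 and C11–C12 of 17 leaves the bicyclic cyclobutene 14 and cyclobutene 16, whose four carbons are ring D and whose alkene carbons become C8 and C11; 16 comes from bromide 15 by elimination. This double cut forms two rings and four stereocentres in one step, leaves no auxiliary atoms on the hydrocarbon, and never passes through a ladder intermediate that still carries a double bond in a doubly fused four-membered ring. Growing ring C by cyclopropanation of 14 followed by a second carbene ring enlargement was considered and set aside: that carbene would sit on a far more strained cyclopropane and is expected to fall back to 14 by loss of a two-carbon fragment. The forward reaction is a copper-catalysed [2+2] photocycloaddition of two unactivated strained alkenes; it must take the exo face of 14, anti to ring A, and place ring D anti to ring B.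

Ring B is the centre of the plan. In 14 the bond C4–C12 is cut and C12 is left on C7 alone as a carbene centre, which gives cyclopropylcarbene 13; 13 is traced through diazoalkane 12 and salt 11 to tosylhydrazone 10. Cutting C5–C7 instead is the same operation. This cut turns a four-membered ring, which would have to be added to an unbiased cyclohexene face, into a three-membered ring that can be delivered intramolecularly. The forward step then only enlarges the ring by one carbon, and no stereocentre is formed or touched.

Hydrazone 10 is the silyl ether of hydroxy hydrazone 9, the condensation product of lactol 8, and 8 is the half-reduced form of lactone 7. In 7 the carbons that become C7 and C12 are already in place, C12 as the lactone carbonyl and C7 as the cyclopropane apex, and the C1′ oxygen is the lactone oxygen. These three steps only change oxidation level and free the alcohol for protection.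

The cyclopropane of 7 is cut at C4–C7 and C5–C7, which leads to diazoacetate 6, the diazoacetic ester of alcohol 2. Because the carbenoid carbon hangs from C1′, it can reach the alkene only from the face that carries C1′. This fixes C4 and C5 cis to the chain, as required in 27, and lets the one purchased stereocentre control the other two of ring A. Ester 6 is made from bromoacetate 4 by way of 5, 4 from alcohol 2 and acyl bromide 3, and 2 from acid 1.

## Alternatives that were turned down

Alternative 1: The ladder carbons C4, C5 and C7–C12 are taken from the perimeter of cyclooctatetraene A1, ring A is annulated onto the cyclobutene of its bicyclic valence isomer, and the key disconnection is the C8–C11 bond. In the forward direction the cyclohexa-1,3-diene ring of triene A2 is irradiated and closes by a disrotatory 4π electrocyclisation, which turns that ring into rings C and D and gives the meso ladderene A3.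
- For: A1 is cheap and supplies all eight ladder carbons, the electrocyclisations add no atoms that must be removed later, and the cis fusions follow from orbital symmetry. In carbon economy for the ladder this plan is stronger than the chosen one.
- Against: A3 has a mirror plane and no substituent at C1. The chain, the C1 configuration and the absolute configuration would all depend on a late differentiation of the enantiotopic carbons of a cis-disubstituted cyclohexene, in the presence of a more reactive four-membered-ring double bond. The photochemical closure of A2 can occur on either face of the diene, so nothing in the structure enforces the anti ladder. A2 and A3 are both thermally labile valence isomers.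
- Comparison: the chosen route gives up the economy of A1 but buys C1 in the right configuration, lets it dictate C4 and C5 through a tether, and never carries an unsaturated ladder.

Alternative 2: Ring A is cut at C3–C4 and C5–C6, which leads to cyclobut-2-enone A4 and the chain-bearing diene A5. The forward key step is a Diels–Alder reaction of A4, activated by a chiral Lewis acid, with A5; the usual 1,4-orientation puts the chain on C1 and gives the cis-fused cyclobutanone A6 with the carbonyl at C12.
- For: the plan is convergent, the whole C8 chain is present from the start, so no late homologation and no epimerisable C1′ aldehyde are needed, and ring B arrives with a carbonyl handle. On convergence and chain economy it is as strong as or stronger than the chosen route.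
- Against: A4 is a labile dienophile that must be prepared and used at once, and A5 needs several steps. The configuration of C4 and C5 depends entirely on the catalyst's discrimination of an almost unbiased 2-alkyldiene. C1 is still trigonal in A6, so it must be set later by hydrogenation of C1=C2 under the weak facial bias of a cyclobutane two or three bonds away.
- Comparison: two separate stereochemical events, neither secured by the substrate, replace the single purchased centre of the chosen route, which sets C4 and C5 by intramolecular delivery and never creates C1.

Alternative 3: Ring C is cut at C7–C8 and C11–C12, with a cyclopentanone standing in for ring D. In the forward direction triplet cyclopent-2-enone A7 adds to the strained C7=C12 bond of cis-bicyclo[4.2.0]octa-3,7-diene A8 to give the tetracyclic ketone A9; ring contraction and loss of the extra carbon would then give ring D.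
- For: enone photocycloaddition to a strained cyclobutene is dependable, the exo face and the anti arrangement are favoured sterically, and the two orientations of the carbonyl converge once the extra carbon is excised. For building ring C this plan stands on firmer ground than the crossed photocycloaddition of step 10, and it is kept as the fallback for that step.
- Against: A8 is achiral and A9 racemic, so the C1 substituent and the absolute configuration again need a late differentiation of the enantiotopic ends of the ring A alkene. Contraction and excision cost four or five steps, the last through a radical on the ladder, and A8 must itself be synthesised.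
- Comparison: the chosen route offers a C1 centre fixed from the start and forms rings C and D without auxiliary carbon.

Key step: step 8

## Route

Step 1
Reactants: 1 (S)-cyclohex-3-ene-1-carboxylic acid
Product: 2 [(1S)-cyclohex-3-en-1-yl]methanol
Conditions: LiAlH4, THF, 0 °C to rt; NaOH (aq) work-up
Reagents that add atoms: none
Why: Hydride reduction of a carboxylic acid to the primary alcohol; the carboxylate formed first cannot enolise, so C1 keeps its configuration, and the isolated alkene is inert to LiAlH4.

Step 2
Reactants: 2 [(1S)-cyclohex-3-en-1-yl]methanol; 3 bromoacetyl bromide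
Product: 4 [(1S)-cyclohex-3-en-1-yl]methyl 2-bromoacetate
Conditions: pyridine, CH2Cl2, 0 °C
Reagents that add atoms: none
Why: O-Acylation of a primary alcohol by an acyl bromide; attack at the acyl carbon is much faster than displacement of the α-bromide.

Step 3
Reactants: 4 [(1S)-cyclohex-3-en-1-yl]methyl 2-bromoacetate
Product: 6 [(1S)-cyclohex-3-en-1-yl]methyl 2-diazoacetate, via N-alkyl ditosylhydrazide 5 (not isolated)
Conditions: TsNHNHTs (2 equiv), DBU (5 equiv), THF, 0 °C
Reagents that add atoms: N,N′-bis(p-toluenesulfonyl)hydrazine, Cc1ccc(cc1)S(=O)(=O)NNS(=O)(=O)c1ccc(C)cc1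
Why: Known preparation of diazoacetates from bromoacetates: N-alkylation of the ditosylhydrazine gives 5, and two base-induced eliminations of sulfinate leave the diazo group; the conditions are mild enough for the ester and the alkene.

Step 4
Reactants: 6 [(1S)-cyclohex-3-en-1-yl]methyl 2-diazoacetate
Product: 7 4-oxatricyclo[4.3.1.0^2,9]decan-3-one (cyclopropane C4–C5–C7 on the C1′ face of ring A; lactone carbonyl C12 endo on C7)
Conditions: Cu(MeCN)4PF6 (5 mol%), CH2Cl2, reflux; slow syringe-pump addition of 6 (high dilution)
Reagents that add atoms: none
Why: Intramolecular carbenoid cyclopropanation of an alkenyl diazoacetate; a copper carbenoid is chosen because it adds to alkenes far more readily than it inserts into C–H bonds. The carbenoid carbon hangs from C1′ and reaches the C4=C5 bond only from the C1′ face with ring A in a boat-like conformer, so C4 and C5 are set cis to C1′ and the ester carbon on C7 is necessarily endo.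

Step 5
Reactants: 7 4-oxatricyclo[4.3.1.0^2,9]decan-3-one
Product: 8 4-oxatricyclo[4.3.1.0^2,9]decan-3-ol (lactol, both anomers)
Conditions: i-Bu2AlH (1.1 equiv), CH2Cl2, −78 °C; aq. KNaC4H4O6 work-up
Reagents that add atoms: none
Why: Partial reduction of a lactone; the aluminium hemiacetal is stable at −78 °C and gives the lactol on work-up. The new hemiacetal centre forms as a mixture and disappears in the next step.

Step 6
Reactants: 8 4-oxatricyclo[4.3.1.0^2,9]decan-3-ol
Product: 9 (E)-tosylhydrazone of (3S)-3-(hydroxymethyl)bicyclo[4.1.0]heptane-7-endo-carbaldehyde (hydroxymethyl cis to the cyclopropane)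
Conditions: TsNHNH2 (slight excess), MeOH, rt
Reagents that add atoms: p-toluenesulfonohydrazide, Cc1ccc(cc1)S(=O)(=O)NN
Why: The lactol is in equilibrium with the endo hydroxy aldehyde, which condenses with the hydrazide to the (E)-tosylhydrazone; a seven-membered cyclic N,O-acetal is not expected to compete.

Step 7
Reactants: 9 hydroxy tosylhydrazone
Product: 10 (E)-tosylhydrazone of (3S)-3-[(tert-butyldimethylsilyloxy)methyl]bicyclo[4.1.0]heptane-7-endo-carbaldehyde (silyloxymethyl cis to the cyclopropane)
Conditions: TBSCl, imidazole, DMF, 0 °C to rt; aqueous work-up
Reagents that add atoms: tert-butyldimethylsilyl chloride, CC(C)(C)[Si](C)(C)Cl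
Why: Silylation of the primary alcohol; any silyl group taken up by the sulfonamide nitrogen is lost on aqueous work-up. The ether removes the O–H bond that a carbene would otherwise attack.

Step 8
Reactants: 10 silyl ether tosylhydrazone
Product: 14 (3S)-all-cis-3-[(tert-butyldimethylsilyloxy)methyl]bicyclo[4.2.0]oct-7-ene, via sodium tosylhydrazonide 11 (not isolated), via diazoalkane 12 (not isolated), via cyclopropylcarbene 13 (not isolated)
Conditions: NaH (1.05 equiv), THF, 0 °C to rt; evaporate; salt added slowly to diglyme at 130 °C (high dilution)
Reagents that add atoms: none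
Why: Deprotonation gives salt 11, which on heating in an aprotic medium loses p-toluenesulfinate to give diazoalkane 12 and then, with loss of N2, the singlet cyclopropylcarbene 13 (aprotic Bamford–Stevens reaction). In 13 the empty orbital on C12 lies next to the two bent, electron-rich ring bonds C7–C4 and C7–C5; one of them migrates to C12 in a 1,2-carbon shift, so that C12 becomes bonded to C4 while C7 and C12 become the double bond. The closest known reaction type is the ring enlargement of cyclopropylcarbenes, generated from cyclopropanecarbaldehyde tosylhydrazones, to cyclobutenes, which includes bicyclo[n.1.0]alkane cases. Ring B is thus closed not by cyclisation of a chain but by one-carbon enlargement of the three-membered ring, the carbene carbon being inserted into a ring bond. No stereocentre is created: C7 and C12 end up trigonal, the migrating carbon keeps its configuration, and C4 and C5, fixed cis to C1′ in step 4, are carried over unchanged; migration of the C5 bond gives the identical product, and the endo position of the carbene carbon is of no consequence. The step needs chemoselectivity for the 1,2-carbon shift over fragmentation into an alkene and an alkyne, over 1,2-hydrogen shift to an alkylidenecyclopropane and over azine formation. This is secured by the strain and alignment of the ring bonds in the bisected carbene conformation, by the absence of any O–H bond (silyl ether), by the aprotic medium, which keeps 12 from being protonated to a cyclopropylcarbinyl cation, and by high dilution at a moderate temperature.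

Step 9
Reactants: 15 bromocyclobutane
Product: 16 cyclobutene
Conditions: KOt-Bu, DMSO, rt to 50 °C; N2 stream into a −78 °C trap
Reagents that add atoms: none
Why: E2 dehydrobromination of a secondary bromide by a hindered base in a dipolar aprotic solvent; the gaseous alkene leaves the mixture as it forms.

Step 10
Reactants: 14 (3S)-all-cis-3-[(tert-butyldimethylsilyloxy)methyl]bicyclo[4.2.0]oct-7-ene; 16 cyclobutene
Product: 17 10-[(tert-butyldimethylsilyloxy)methyl]tetracyclo[6.4.0.0^2,7.0^3,6]dodecane (cis,anti,cis,anti,cis ladder; CH2O on C1 cis to ring B)
Conditions: (CuOTf)2·C6H6 (cat.), Et2O, large excess of 16, hν (254 nm, quartz, sealed tube), 0 °C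
Reagents that add atoms: none
Why: Copper-catalysed [2+2] photocycloaddition of two strained cycloalkenes, a pure addition that proceeds within a bis(alkene) complex of CuOTf and is known to join cyclobutene-type alkenes into anti ladders; a roughly fifteenfold excess of the volatile partner 16 directs 14 into the crossed adduct. C7 and C12 are set by addition to the exo face of 14, away from ring A; C8 and C11 are cis because the addition is suprafacial on 16, and they lie anti to ring B because ring D points away from ring B in the complex.

Step 11
Reactants: 17 silyl ether of the ladder alcohol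
Product: 18 (tetracyclo[6.4.0.0^2,7.0^3,6]dodecan-10-yl)methanol (same configuration)
Conditions: Bu4NF, THF, rt
Reagents that add atoms: none
Why: Fluoride cleavage of a silyl ether; the saturated hydrocarbon core is inert.

Step 12
Reactants: 18 ladder alcohol
Product: 19 tetracyclo[6.4.0.0^2,7.0^3,6]dodecane-10-carbaldehyde (same configuration)
Conditions: Dess–Martin periodinane, pyridine, CH2Cl2, 0 °C to rt
Reagents that add atoms: none
Why: Dess–Martin oxidation of a primary alcohol under buffered, nearly neutral conditions, which should leave the α-stereocentre C1 untouched; the aldehyde is used at once.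

Step 13
Reactants: 20 cis-2-phenyl-1,3-dioxan-5-ol; 21 1,7-dibromoheptane
Product: 22 cis-5-[(7-bromoheptyl)oxy]-2-phenyl-1,3-dioxane
Conditions: NaH, DMF, 0 °C to rt; 21 in fourfold excess
Reagents that add atoms: none
Why: Williamson ether synthesis; the excess of dibromide suppresses double alkylation. The benzylidene acetal blocks both primary hydroxyl groups of glycerol, so only O-2 is alkylated.

Step 14
Reactants: 22 cis-5-[(7-bromoheptyl)oxy]-2-phenyl-1,3-dioxane
Product: 23 {7-[(cis-2-phenyl-1,3-dioxan-5-yl)oxy]heptyl}triphenylphosphonium bromide
Conditions: PPh3, MeCN, 80 °C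
Reagents that add atoms: triphenylphosphine, c1ccc(cc1)P(c1ccccc1)c1ccccc1
Why: SN2 quaternisation of the phosphine by a primary bromide; the acetal and the ether are inert.

Step 15
Reactants: 23 phosphonium bromide; 19 ladder aldehyde
Product: 25 cis-5-{[(7Z)-8-(tetracyclo[6.4.0.0^2,7.0^3,6]dodecan-10-yl)oct-7-en-1-yl]oxy}-2-phenyl-1,3-dioxane, via phosphonium ylide 24 (not isolated)
Conditions: NaN(SiMe3)2 (0.95 equiv based on 23), THF, −78 to 0 °C; then 19, −78 °C to rt
Reagents that add atoms: none
Why: Wittig reaction of a non-stabilised ylide with an aldehyde, forming C1′=C2′ (Z expected, geometry irrelevant). The ylide is preformed with a deficit of base and the aldehyde is added cold, so that addition to the carbonyl group outruns enolisation at C1.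

Step 16
Reactants: 25 Z-alkene
Product: 26 cis-5-{[8-(tetracyclo[6.4.0.0^2,7.0^3,6]dodecan-10-yl)octyl]oxy}-2-phenyl-1,3-dioxane
Conditions: 2-O2NC6H4SO2NHNH2, Et3N, CH2Cl2, rt
Reagents that add atoms: none
Why: Diimide reduction: concerted syn transfer of H2 to the unhindered disubstituted alkene without a metal, so the cyclobutane bonds and the benzylic acetal C–O bonds are not at risk.

Step 17
Reactants: 26 benzylidene acetal
Product: 27 2-{[8-(tetracyclo[6.4.0.0^2,7.0^3,6]dodecan-10-yl)octyl]oxy}propane-1,3-diol (CNP0193334.1)
Conditions: 2 M HCl (aq), THF, 40 °C
Reagents that add atoms: none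
Why: Acid hydrolysis of the benzylidene acetal frees the 1,3-diol; the dialkyl ether and the saturated ladder are stable to dilute acid, and no stereocentre is involved.

## Compound list

1 | (S)-cyclohex-3-ene-1-carboxylic acid | OC(=O)[C@H]1CCC=CC1 | starting material
2 | [(1S)-cyclohex-3-en-1-yl]methanol | OC[C@H]1CCC=CC1 | intermediate
3 | bromoacetyl bromide | BrCC(Br)=O | starting material
4 | [(1S)-cyclohex-3-en-1-yl]methyl 2-bromoacetate | BrCC(=O)OC[C@H]1CCC=CC1 | intermediate
5 | [(1S)-cyclohex-3-en-1-yl]methyl 2-[1,2-bis(p-toluenesulfonyl)hydrazin-1-yl]acetate (not isolated) | Cc1ccc(cc1)S(=O)(=O)NN(CC(=O)OC[C@H]1CCC=CC1)S(=O)(=O)c1ccc(C)cc1 | intermediate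
6 | [(1S)-cyclohex-3-en-1-yl]methyl 2-diazoacetate | [N-]=[N+]=CC(=O)OC[C@H]1CCC=CC1 | intermediate
7 | 4-oxatricyclo[4.3.1.0^2,9]decan-3-one (lactone bridging the endo carboxyl on C7 and the cis hydroxymethyl on C1) | O=C1OC[C@H]2CC[C@@H]3[C@H](C2)[C@@H]31 | intermediate
8 | 4-oxatricyclo[4.3.1.0^2,9]decan-3-ol (lactol, both anomers) | OC1OC[C@H]2CC[C@@H]3[C@H](C2)[C@@H]31 | intermediate
9 | (E)-tosylhydrazone of (3S)-3-(hydroxymethyl)bicyclo[4.1.0]heptane-7-endo-carbaldehyde, hydroxymethyl cis to the cyclopropane | OC[C@H]1CC[C@@H]2[C@H](C1)[C@@H]2/C=N/NS(=O)(=O)c1ccc(C)cc1 | intermediate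
10 | (E)-tosylhydrazone of (3S)-3-[(tert-butyldimethylsilyloxy)methyl]bicyclo[4.1.0]heptane-7-endo-carbaldehyde, silyloxymethyl cis to the cyclopropane | CC(C)(C)[Si](C)(C)OC[C@H]1CC[C@@H]2[C@H](C1)[C@@H]2/C=N/NS(=O)(=O)c1ccc(C)cc1 | intermediate
11 | sodium salt of tosylhydrazone 10 (not isolated) | CC(C)(C)[Si](C)(C)OC[C@H]1CC[C@@H]2[C@H](C1)[C@@H]2/C=N/[N-]S(=O)(=O)c1ccc(C)cc1.[Na+] | intermediate
12 | (3S)-3-[(tert-butyldimethylsilyloxy)methyl]-7-endo-(diazomethyl)bicyclo[4.1.0]heptane (not isolated) | CC(C)(C)[Si](C)(C)OC[C@H]1CC[C@@H]2[C@H](C1)[C@@H]2C=[N+]=[N-] | intermediate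
13 | {(3S)-3-[(tert-butyldimethylsilyloxy)methyl]bicyclo[4.1.0]heptan-7-yl}carbene (not isolated) | CC(C)(C)[Si](C)(C)OC[C@H]1CC[C@@H]2[C@H](C1)[C@@H]2[CH] | intermediate
14 | (3S)-all-cis-3-[(tert-butyldimethylsilyloxy)methyl]bicyclo[4.2.0]oct-7-ene (H1, H3 and H6 on one face) | CC(C)(C)[Si](C)(C)OC[C@H]1CC[C@@H]2[C@H](C1)C=C2 | intermediate
15 | bromocyclobutane | BrC1CCC1 | starting material
16 | cyclobutene | C1=CCC1 | intermediate
17 | 10-[(tert-butyldimethylsilyloxy)methyl]tetracyclo[6.4.0.0^2,7.0^3,6]dodecane, cis,anti,cis,anti,cis, CH2O cis to ring B | CC(C)(C)[Si](C)(C)OC[C@H]1CC[C@@H]2[C@H](C1)[C@H]1[C@@H]3CC[C@@H]3[C@@H]21 | intermediate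
18 | (tetracyclo[6.4.0.0^2,7.0^3,6]dodecan-10-yl)methanol, same configuration | OC[C@H]1CC[C@@H]2[C@H](C1)[C@H]1[C@@H]3CC[C@@H]3[C@@H]21 | intermediate
19 | tetracyclo[6.4.0.0^2,7.0^3,6]dodecane-10-carbaldehyde, same configuration | O=C[C@H]1CC[C@@H]2[C@H](C1)[C@H]1[C@@H]3CC[C@@H]3[C@@H]21 | intermediate
20 | cis-2-phenyl-1,3-dioxan-5-ol (1,3-O-benzylideneglycerol) | O[C@@H]1CO[C@H](c2ccccc2)OC1 | starting material
21 | 1,7-dibromoheptane | BrCCCCCCCBr | starting material
22 | cis-5-[(7-bromoheptyl)oxy]-2-phenyl-1,3-dioxane | BrCCCCCCCO[C@@H]1CO[C@H](c2ccccc2)OC1 | intermediate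
23 | {7-[(cis-2-phenyl-1,3-dioxan-5-yl)oxy]heptyl}triphenylphosphonium bromide | [Br-].c1ccc(cc1)[P+](c1ccccc1)(c1ccccc1)CCCCCCCO[C@@H]1CO[C@H](c2ccccc2)OC1 | intermediate
24 | {7-[(cis-2-phenyl-1,3-dioxan-5-yl)oxy]heptylidene}triphenylphosphorane (not isolated) | c1ccc(cc1)P(c1ccccc1)(c1ccccc1)=CCCCCCCO[C@@H]1CO[C@H](c2ccccc2)OC1 | intermediate
25 | cis-5-{[(7Z)-8-(tetracyclo[6.4.0.0^2,7.0^3,6]dodecan-10-yl)oct-7-en-1-yl]oxy}-2-phenyl-1,3-dioxane | O([C@@H]1CO[C@H](c2ccccc2)OC1)CCCCCC/C=C\[C@H]1CC[C@@H]2[C@H](C1)[C@H]1[C@@H]3CC[C@@H]3[C@@H]21 | intermediate
26 | cis-5-{[8-(tetracyclo[6.4.0.0^2,7.0^3,6]dodecan-10-yl)octyl]oxy}-2-phenyl-1,3-dioxane | O([C@@H]1CO[C@H](c2ccccc2)OC1)CCCCCCCC[C@H]1CC[C@@H]2[C@H](C1)[C@H]1[C@@H]3CC[C@@H]3[C@@H]21 | intermediate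
27 | 2-{[8-(tetracyclo[6.4.0.0^2,7.0^3,6]dodecan-10-yl)octyl]oxy}propane-1,3-diol, C1 (S), all-anti ladder, chain cis to ring B (CNP0193334.1) | OCC(CO)OCCCCCCCC[C@H]1CC[C@@H]2[C@H](C1)[C@H]1[C@@H]3CC[C@@H]3[C@@H]21 | target

## Step count and least certain steps

Total: 17 steps. Longest linear sequence: 14 steps from 1 (steps 1–8, 10–12, 15–17); side branches are step 9 and steps 13–14.

**Step 8 (key step).** The most likely failure is fragmentation of carbene 13 by cleavage of both C7–C4 and C7–C5, together with hydrogen shift, capture of the endo carbene centre by the nearby ether oxygen or bimolecular azine formation, in place of the 1,2-carbon shift.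

Fallback: ring B is built by ketene cycloaddition instead, setting out from 2 and returning at 14. Alcohol 2 is silylated to tert-butyl{[(1S)-cyclohex-3-en-1-yl]methoxy}dimethylsilane F1. Dichloroketene, generated from Cl3CCOCl and Zn–Cu couple in Et2O, adds to the alkene to give the dichlorocyclobutanone F2 together with its facial and positional isomers. Zn in AcOH removes the chlorines to give cyclobutanone F3, and at this stage the isomers with ring B cis to C1′ are separated from the trans ones. The tosylhydrazone F4 is then taken through a Shapiro reaction (n-BuLi, 2.2 equiv, THF, −78 to 0 °C, then water), which gives the C7=C12 alkene from either carbonyl position and rejoins the route at 14. The price is the loss of the tether: the ketene adds to both faces of the alkene, so a diastereomer separation and a loss of material must be accepted.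

**Step 10.** The most likely failure is homodimerisation of 14 or of 16 in place of crossed addition, or poor light uptake by the mixed copper complex, so that 14 is converted slowly or unselectively.

Fallback: rings C and D are built stepwise by enone photocycloaddition and ring contraction, setting out from 14 and returning at 17. Irradiation of 14 with cyclopent-2-enone (350 nm, CH2Cl2) gives the exo, anti cyclopentanone photoadduct F5; either orientation of the carbonyl is usable. Formylation (HCO2Et, NaH) gives the hydroxymethylene ketone F6, and deformylative diazo transfer (4-acetamidobenzenesulfonyl azide, Et3N) gives the α-diazoketone F7. A photochemical Wolff rearrangement in aqueous THF contracts the five-membered ring to the ring D carboxylic acid F8. Its Barton ester F9 (N-hydroxypyridine-2-thione, DCC) is photolysed in the presence of t-BuSH, which removes the extra carbon and rejoins the route at 17.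

**Step 4.** The most likely failure is insertion of the carbenoid into the C1–H bond (five-membered lactone) or carbene dimerisation, in place of closure of the seven-membered lactone ring onto the alkene.

Fallback: the tether is shortened to an all-carbon one, setting out from 1 and returning at 7. Acid 1 is converted to the acid chloride F10 ((COCl)2, cat. DMF) and with CH2N2 to the diazoketone F11. Wolff rearrangement (PhCO2Ag, Et3N, aqueous dioxane) completes the Arndt–Eistert homologation to 2-[(1S)-cyclohex-3-en-1-yl]acetic acid F12, with retention at C1. The sequence is repeated through the acid chloride F13 to the diazoketone F14. Its copper carbenoid (Cu(acac)2, toluene, 80 °C) closes a six-membered ketone ring onto the C1′ face of the alkene and gives the tricyclic ketone F15. Baeyer–Villiger oxidation (CF3CO3H, Na2HPO4, CH2Cl2), with migration of the primary carbon C1′ in preference to the cyclopropyl carbon, inserts the oxygen next to C1′ and rejoins the route at lactone 7.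

**Step 15.** The most likely failure is enolisation of aldehyde 19 by the basic ylide, that is epimerisation at C1, before olefination.

Fallback: C1′–C2′ is formed by alkyl–alkyl coupling, setting out from 18 and 22 and returning at 26. Alcohol 18 is converted to the tosylate F16 (TsCl, pyridine), and bromide 22 to the Grignard reagent F17 (Mg, THF). Coupling catalysed by Li2CuCl4 (THF, −20 °C to rt) joins the two carbons directly and rejoins the route at 26, so that neither aldehyde 19 nor alkene 25 is needed.

## Further compounds

F1 | step 8 | tert-butyl{[(1S)-cyclohex-3-en-1-yl]methoxy}dimethylsilane | CC(C)(C)[Si](C)(C)OC[C@H]1CCC=CC1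
F2 | step 8 | all-cis-3-[(tert-butyldimethylsilyloxy)methyl]-8,8-dichlorobicyclo[4.2.0]octan-7-one (carbonyl on C12; isomer leading to 14) | CC(C)(C)[Si](C)(C)OC[C@H]1CC[C@@H]2[C@H](C1)C(Cl)(Cl)C2=O
F3 | step 8 | all-cis-3-[(tert-butyldimethylsilyloxy)methyl]bicyclo[4.2.0]octan-7-one | CC(C)(C)[Si](C)(C)OC[C@H]1CC[C@@H]2[C@H](C1)CC2=O
F4 | step 8 | tosylhydrazone of F3 | CC(C)(C)[Si](C)(C)OC[C@H]1CC[C@@H]2[C@H](C1)CC2=NNS(=O)(=O)c1ccc(C)cc1
F5 | step 10 | exo, anti cyclopentanone photoadduct of 14 (carbonyl on C8 shown) | CC(C)(C)[Si](C)(C)OC[C@H]1CC[C@@H]2[C@H](C1)[C@H]1[C@@H]3C(=O)CC[C@@H]3[C@@H]21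
F6 | step 10 | α-(hydroxymethylene) ketone from F5 | CC(C)(C)[Si](C)(C)OC[C@H]1CC[C@@H]2[C@H](C1)[C@H]1[C@@H]3C(=O)C(=CO)C[C@@H]3[C@@H]21
F7 | step 10 | α-diazoketone from F6 | CC(C)(C)[Si](C)(C)OC[C@H]1CC[C@@H]2[C@H](C1)[C@H]1[C@@H]3C(=O)C(=[N+]=[N-])C[C@@H]3[C@@H]21
F8 | step 10 | ring D carboxylic acid of silyl ether 17 (carboxyl on C9, both epimers) | CC(C)(C)[Si](C)(C)OC[C@H]1CC[C@@H]2[C@H](C1)[C@H]1[C@@H]3C(C(O)=O)C[C@@H]3[C@@H]21
F9 | step 10 | Barton ester (2-thioxopyridin-1(2H)-yl ester) of F8 | CC(C)(C)[Si](C)(C)OC[C@H]1CC[C@@H]2[C@H](C1)[C@H]1[C@@H]3C(C(=O)On4ccccc4=S)C[C@@H]3[C@@H]21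
F10 | step 4 | (1S)-cyclohex-3-ene-1-carbonyl chloride | ClC(=O)[C@H]1CCC=CC1
F11 | step 4 | 2-diazo-1-[(1S)-cyclohex-3-en-1-yl]ethan-1-one | [N-]=[N+]=CC(=O)[C@H]1CCC=CC1
F12 | step 4 | 2-[(1S)-cyclohex-3-en-1-yl]acetic acid | OC(=O)C[C@H]1CCC=CC1
F13 | step 4 | 2-[(1S)-cyclohex-3-en-1-yl]acetyl chloride | ClC(=O)C[C@H]1CCC=CC1
F14 | step 4 | 1-diazo-3-[(1S)-cyclohex-3-en-1-yl]propan-2-one | [N-]=[N+]=CC(=O)C[C@H]1CCC=CC1
F15 | step 4 | tricyclo[3.3.1.0^2,8]nonan-3-one (cyclopropane on the C1′ face, carbonyl carbon endo) | O=C1C[C@H]2CC[C@@H]3[C@H](C2)[C@@H]31
F16 | step 15 | (tetracyclo[6.4.0.0^2,7.0^3,6]dodecan-10-yl)methyl p-toluenesulfonate | Cc1ccc(cc1)S(=O)(=O)OC[C@H]1CC[C@@H]2[C@H](C1)[C@H]1[C@@H]3CC[C@@H]3[C@@H]21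
F17 | step 15 | {7-[(cis-2-phenyl-1,3-dioxan-5-yl)oxy]heptyl}magnesium bromide | Br[Mg]CCCCCCCO[C@@H]1CO[C@H](c2ccccc2)OC1
A1 | alternative 1 | cyclooctatetraene | C1=CC=CC=CC=C1
A2 | alternative 1 | cis,anti,cis-tricyclo[6.4.0.0^2,7]dodeca-3,5,10-triene (cyclohexene-fused bicyclo[4.2.0]octa-2,4-diene) | C1=CC[C@@H]2[C@H](C1)[C@H]1C=CC=C[C@@H]21
A3 | alternative 1 | meso [3]-ladderene fused to cyclohexene | C1=CC[C@@H]2[C@H](C1)[C@H]1[C@@H]3C=C[C@@H]3[C@@H]21
A4 | alternative 2 | cyclobut-2-en-1-one | O=C1C=CC1
A5 | alternative 2 | tert-butyldimethyl[(9-methylideneundec-10-en-1-yl)oxy]silane (2-(8-silyloxyoctyl)buta-1,3-diene) | C=CC(=C)CCCCCCCCO[Si](C)(C)C(C)(C)C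
A6 | alternative 2 | chain-bearing cis-bicyclo[4.2.0]oct-3-en-7-one | CC(C)(C)[Si](C)(C)OCCCCCCCCC1=CC[C@@H]2[C@H](C1)CC2=O
A7 | alternative 3 | cyclopent-2-en-1-one | O=C1C=CCC1
A8 | alternative 3 | cis-bicyclo[4.2.0]octa-3,7-diene | C1=CC[C@@H]2[C@H](C1)C=C2
A9 | alternative 3 | tetracyclic cyclopentanone photoadduct (one orientation) | C1=CC[C@@H]2[C@H](C1)[C@H]1[C@@H]3C(=O)CC[C@@H]3[C@@H]21
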